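**Retrosynthetic overview**

1. Target 25 ⇒ tribenzyl ether 24 (three O-benzyl cleavages) ⇒ lactol 22, in which C1' of the chain still carries its formyl carbon, closed as a temporary six-membered lactol on O7 of ring B.
2. Key disconnection of 22: the methine–C1' and O7–C(lactol) bonds, giving ring B o-quinone methide 21 (from sulfone 18) and the enamine of 6-methylheptanal 19. The feature used: the methine C–H joining C6 of ring A to C6 of ring B is ortho to the 7-hydroxyl of ring B, so it can be the exocyclic carbon of an o-quinone methide. Ring A, with O5 and O7 benzylated, cannot form one; a methide on ring A would lead to the opposite methine.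
3. Sulfone 18 ⇒ ring A aldehyde 16 + ring B phenol 7 + p-toluenesulfinic acid (methine–C6 of ring B and methine–S bonds).
4. Both chromans ⇒ phloroglucinol 1: Friedel–Crafts acylation, benzylation of the para oxygen, prenyl annulation (the pyran can then close only on an oxygen ortho to the ketone); ring A also gets C6-formylation and 7-O-benzylation.
5. Ring order: benzene rings bought; pyran of ring B (step 3); pyran of ring A (step 7); temporary lactol ring (step 11), opened again in step 12.

Key step: step 11

Remarks: chroman numbering (O1, C2, C3, C4, C4a, C5–C8, C8a) is used for both bicycles; ring A carries the (R)-2-methylbutanoyl group, ring B the isobutyryl group; C1' is the chain carbon bound to the methine.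
Assumption: 6-methylheptanal 19 is taken as purchasable and distilled before use; the sense of induction in step 11 is assigned by analogy and is to be confirmed on 22 before step 12.

**Route**

Step 1
Reactants: 1 phloroglucinol; 2 isobutyryl chloride
Product: 3 2-methyl-1-(2,4,6-trihydroxyphenyl)propan-1-one
Conditions: AlCl3 (3.5 equiv), PhNO2/CH2Cl2, 0 °C to rt; then ice/aq. HCl
Reagents that add atoms: none
Why: Friedel–Crafts C-acylation of the very electron-rich triol; the aluminium chelate of the product ketone is deactivated, so the reaction should stop at monoacylation.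

Step 2
Reactants: 3 2-methyl-1-(2,4,6-trihydroxyphenyl)propan-1-one
Product: 4 1-[4-(benzyloxy)-2,6-dihydroxyphenyl]-2-methylpropan-1-one
Conditions: BnBr (1.0 equiv), K2CO3 (1.0 equiv), DMF, 0 °C to rt
Reagents that add atoms: benzyl bromide, BrCc1ccccc1
Why: Williamson etherification at the hydroxyl para to the carbonyl, which is the most acidic one (its anion is a vinylogous carboxylate) and is not hydrogen-bonded; one equivalent of halide limits dibenzylation, and the ether blocks the para oxygen for the annulation.

Step 3
Reactants: 4 1-[4-(benzyloxy)-2,6-dihydroxyphenyl]-2-methylpropan-1-one; 5 2-methylbut-3-en-2-ol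
Product: 7 1-[5-(benzyloxy)-7-hydroxy-2,2-dimethylchroman-8-yl]-2-methylpropan-1-one (ring B monomer), via C-prenyl phenol 6 (not isolated)
Conditions: 5 (1.1 equiv), BF3·OEt2 (30 mol %), dioxane, rt then 50 °C
Reagents that add atoms: none
Why: Friedel–Crafts prenylation by the dimethylallyl cation at one of the two equivalent free ring carbons, then acid-catalysed Markovnikov hydroalkoxylation of the prenyl alkene; since the para oxygen is benzylated, the tertiary cation can only be captured by a hydroxyl ortho to the ketone, which fixes the 8-acyl chroman, and the limited amount of 5 should keep a second annulation low.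

Step 4
Reactants: 8 (R)-2-methylbutanoic acid
Product: 9 (R)-2-methylbutanoyl chloride
Conditions: (COCl)2 (1.1 equiv), DMF (cat.), CH2Cl2, 0 °C to rt; volatiles removed cold, used as a CH2Cl2 solution
Reagents that add atoms: oxalyl chloride, O=C(Cl)C(=O)Cl
Why: acid chloride formation through chloroiminium activation; no base is present, so no ketene can form and the α-stereocentre should be retained.

Step 5
Reactants: 1 phloroglucinol; 9 (R)-2-methylbutanoyl chloride
Product: 10 (2R)-2-methyl-1-(2,4,6-trihydroxyphenyl)butan-1-one
Conditions: AlCl3 (3.5 equiv), PhNO2/CH2Cl2, 0 °C to rt; then ice/aq. HCl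
Reagents that add atoms: none
Why: Friedel–Crafts acylation as in step 1, kept at or below room temperature so that the α-stereocentre brought in with 9 is not enolised; the enantiomeric purity is to be checked at this stage.

Step 6
Reactants: 10 (2R)-2-methyl-1-(2,4,6-trihydroxyphenyl)butan-1-one
Product: 11 (2R)-1-[4-(benzyloxy)-2,6-dihydroxyphenyl]-2-methylbutan-1-one
Conditions: BnBr (1.0 equiv), K2CO3 (1.0 equiv), DMF, 0 °C to rt
Reagents that add atoms: benzyl bromide, BrCc1ccccc1
Why: Williamson etherification of the para hydroxyl as in step 2; in the phenoxide the ketone is a vinylogous carboxylate, so the α-hydrogen should not be removed by carbonate.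

Step 7
Reactants: 11 (2R)-1-[4-(benzyloxy)-2,6-dihydroxyphenyl]-2-methylbutan-1-one; 5 2-methylbut-3-en-2-ol
Product: 13 (2R)-1-[5-(benzyloxy)-7-hydroxy-2,2-dimethylchroman-8-yl]-2-methylbutan-1-one, via C-prenyl phenol 12 (not isolated)
Conditions: 5 (1.1 equiv), BF3·OEt2 (30 mol %), dioxane, rt then 50 °C
Reagents that add atoms: none
Why: Friedel–Crafts prenylation and acid-catalysed hydroalkoxylation as in step 3, with the same regiochemical lock by the para benzyl ether.

Step 8
Reactants: 13 (2R)-1-[5-(benzyloxy)-7-hydroxy-2,2-dimethylchroman-8-yl]-2-methylbutan-1-one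
Product: 15 5-(benzyloxy)-7-hydroxy-2,2-dimethyl-8-[(2R)-2-methylbutanoyl]chroman-6-carbaldehyde, via iminium chloride 14 (not isolated)
Conditions: POCl3 (1.3 equiv), DMF, MeCN, 0 °C to rt; then H2O, 40 °C
Reagents that add atoms: N,N-dimethylformamide, CN(C)C=O; water, O
Why: Vilsmeier–Haack formylation at C6, the only free ring carbon, activated by O5 and O7 (ortho) and O1 (para); the hindered α-branched ketone should not be attacked at room temperature, and water hydrolyses iminium salt 14 to the aldehyde.

Step 9
Reactants: 15 5-(benzyloxy)-7-hydroxy-2,2-dimethyl-8-[(2R)-2-methylbutanoyl]chroman-6-carbaldehyde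
Product: 16 5,7-bis(benzyloxy)-2,2-dimethyl-8-[(2R)-2-methylbutanoyl]chroman-6-carbaldehyde (ring A aldehyde)
Conditions: BnBr (1.5 equiv), K2CO3 (2 equiv), nBu4NI (cat.), DMF, 50 °C
Reagents that add atoms: benzyl bromide, BrCc1ccccc1
Why: Williamson etherification of the remaining 7-hydroxyl, which is hydrogen-bonded between two carbonyls and therefore needs heating; both oxygens flanking C6 of ring A are now blocked, which later forbids a quinone methide on ring A.

Step 10
Reactants: 16 ring A aldehyde; 7 ring B monomer
Product: 18 diarylmethyl p-tolyl sulfone (ring A 5,7-di-O-benzyl; ring B 5-O-benzyl 7-hydroxy; both epimers at the sulfone carbon), via carbinol 17 (not isolated)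
Conditions: p-TolSO2H (2 equiv), p-TsOH·H2O (10 mol %), MgSO4, CH2Cl2, rt
Reagents that add atoms: p-toluenesulfinic acid, Cc1ccc(cc1)S(=O)O
Why: sulfinic acid variant of the three-component Mannich (Betti-type) alkylation of phenols: acid-catalysed Friedel–Crafts hydroxyalkylation at C6 of 7, its only free ring carbon and ortho to the free 7-OH, gives carbinol 17, whose doubly stabilised benzhydryl cation is captured at sulfur by the sulfinate; the sulfone carbon is formed without control and both epimers are used.

Step 11
Reactants: 18 diarylmethyl p-tolyl sulfone; 19 6-methylheptanal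
Product: 22 ring B-fused lactol (3,4-trans; C1' R; anomeric mixture), via enamine 20 (not isolated), via o-quinone methide 21 (not isolated)
Conditions: (S)-2-[diphenyl(trimethylsilyloxy)methyl]pyrrolidine (20 mol %), 19 (3 equiv), Na2CO3 (1.5 equiv), CH2Cl2/H2O, 0 °C to rt
Reagents that add atoms: water, O
Why: Na2CO3 removes the acidic 7-OH proton of ring B and the phenoxide expels p-toluenesulfinate to give o-quinone methide 21 (C7=O, C6=CH–ring A), the α-carbon of the anti E-enamine 20 adds to the exocyclic methide carbon (methine–C1' bond), the re-aromatised O7 phenoxide closes on the iminium carbon in a 6-exo-trig mode (O7–C bond, six-membered N,O-aminal, overall a stepwise inverse-demand hetero-Diels–Alder reaction) and hydrolysis releases lactol 22 and the amine. The closest known reaction is the diarylprolinol silyl ether catalysed formal [4+2] addition of enolisable aldehydes to o-quinone methides set free by base from 2-(1-sulfonylalkyl)phenols, which gives chroman-2-ols. C1' is controlled by the catalyst, whose CPh2(OSiMe3) arm covers one face of the enamine, and the anomeric carbon is not controlled and is removed in step 12. The methine is controlled relative to C1' by an endo-type synclinal approach in which C7=O lies over the enamine nitrogen, the methine hydrogen takes the crowded site between the enamine N–CH carbon and the chain and the twisted ring A points away from the pyrrolidine; by analogy with the syn-selective additions of aldehydes to nitroalkenes under the same (S)-catalyst this should give the 3,4-trans lactol in which ring A, ring B and C1' run clockwise when the methine hydrogen points to the rear, as in the target. The step needs site selectivity in methide formation, secured because O7 of ring B is the only free hydroxyl next to the sulfone carbon (O5 and O7 of ring A and O5 of ring B are benzyl ethers), and it needs high diastereoselectivity, because once C1' is lost a 3,4-cis lactol would end as the wrong methine epimer, so any cis isomer is removed by chromatography here. The two methide geometries can interconvert by reversible sulfinate addition, and only the one with the vinylic hydrogen beside C7=O and ring A beside the out-of-plane 5-benzyloxy group allows this endo approach, so the adduct should arise from that geometry.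

Step 12
Reactants: 22 ring B-fused lactol
Product: 24 tribenzyl ether of the target (methine R), via hydroxy aldehyde 23 (not isolated)
Conditions: RhCl(PPh3)3 (1.2 equiv), PhCN, 110 °C
Reagents that add atoms: none
Why: Tsuji–Wilkinson decarbonylation acting on the ring-opened tautomer 23, as in the decarbonylation of aldoses: oxidative addition of the formyl C–H bond to rhodium, CO de-insertion and C–H reductive elimination turn C1' into a CH2 group and erase both temporary centres, while the methine is not involved and should keep its configuration.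

Step 13
Reactants: 24 tribenzyl ether of the target
Product: 25 target
Conditions: H2 (1 atm), 10% Pd/C, EtOAc, rt
Reagents that add atoms: none
Why: hydrogenolysis of the three benzyl aryl ethers over palladium; the hindered aryl ketones (vinylogous esters), the chroman ethers and both stereocentres should not be touched under neutral conditions.

**Compound list**

1 | phloroglucinol | Oc1cc(O)cc(O)c1 | starting material
2 | isobutyryl chloride | CC(C)C(=O)Cl | starting material
3 | 2-methyl-1-(2,4,6-trihydroxyphenyl)propan-1-one | CC(C)C(=O)c1c(O)cc(O)cc1O | intermediate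
4 | 1-[4-(benzyloxy)-2,6-dihydroxyphenyl]-2-methylpropan-1-one | CC(C)C(=O)c1c(O)cc(OCc2ccccc2)cc1O | intermediate
5 | 2-methylbut-3-en-2-ol | CC(C)(O)C=C | starting material
6 | 1-[4-(benzyloxy)-2,6-dihydroxy-3-(3-methylbut-2-en-1-yl)phenyl]-2-methylpropan-1-one | CC(C)C(=O)c1c(O)cc(OCc2ccccc2)c(CC=C(C)C)c1O | intermediate (not isolated)
7 | 1-[5-(benzyloxy)-7-hydroxy-2,2-dimethylchroman-8-yl]-2-methylpropan-1-one (ring B monomer) | CC(C)C(=O)c1c(O)cc(OCc2ccccc2)c2c1OC(C)(C)CC2 | intermediate
8 | (R)-2-methylbutanoic acid | CC[C@@H](C)C(=O)O | starting material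
9 | (R)-2-methylbutanoyl chloride | CC[C@@H](C)C(=O)Cl | intermediate
10 | (2R)-2-methyl-1-(2,4,6-trihydroxyphenyl)butan-1-one | CC[C@@H](C)C(=O)c1c(O)cc(O)cc1O | intermediate
11 | (2R)-1-[4-(benzyloxy)-2,6-dihydroxyphenyl]-2-methylbutan-1-one | CC[C@@H](C)C(=O)c1c(O)cc(OCc2ccccc2)cc1O | intermediate
12 | (2R)-1-[4-(benzyloxy)-2,6-dihydroxy-3-(3-methylbut-2-en-1-yl)phenyl]-2-methylbutan-1-one | CC[C@@H](C)C(=O)c1c(O)cc(OCc2ccccc2)c(CC=C(C)C)c1O | intermediate (not isolated)
13 | (2R)-1-[5-(benzyloxy)-7-hydroxy-2,2-dimethylchroman-8-yl]-2-methylbutan-1-one | CC[C@@H](C)C(=O)c1c(O)cc(OCc2ccccc2)c2c1OC(C)(C)CC2 | intermediate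
14 | N-[[5-(benzyloxy)-7-hydroxy-2,2-dimethyl-8-[(2R)-2-methylbutanoyl]chroman-6-yl]methylidene]-N-methylmethanaminium chloride | CC[C@@H](C)C(=O)c1c(O)c(C=[N+](C)C)c(OCc2ccccc2)c2c1OC(C)(C)CC2.[Cl-] | intermediate (not isolated)
15 | 5-(benzyloxy)-7-hydroxy-2,2-dimethyl-8-[(2R)-2-methylbutanoyl]chroman-6-carbaldehyde | CC[C@@H](C)C(=O)c1c(O)c(C=O)c(OCc2ccccc2)c2c1OC(C)(C)CC2 | intermediate
16 | 5,7-bis(benzyloxy)-2,2-dimethyl-8-[(2R)-2-methylbutanoyl]chroman-6-carbaldehyde (ring A aldehyde) | CC[C@@H](C)C(=O)c1c(OCc2ccccc2)c(C=O)c(OCc2ccccc2)c2c1OC(C)(C)CC2 | intermediate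
17 | diaryl carbinol: ring A (5,7-di-O-benzyl) and ring B (5-O-benzyl, 7-hydroxy) joined through CH(OH) at their C6 atoms, both carbinol epimers | CC[C@@H](C)C(=O)c1c(OCc2ccccc2)c(C(O)c2c(OCc3ccccc3)c3c(c(C(=O)C(C)C)c2O)OC(C)(C)CC3)c(OCc2ccccc2)c2c1OC(C)(C)CC2 | intermediate (not isolated)
18 | diarylmethyl p-tolyl sulfone: as 17 with 4-methylbenzenesulfonyl in place of hydroxyl, both epimers at the sulfone carbon | CC[C@@H](C)C(=O)c1c(OCc2ccccc2)c(C(c2c(OCc3ccccc3)c3c(c(C(=O)C(C)C)c2O)OC(C)(C)CC3)S(=O)(=O)c2ccc(C)cc2)c(OCc2ccccc2)c2c1OC(C)(C)CC2 | intermediate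
19 | 6-methylheptanal | CC(C)CCCCC=O | starting material
20 | (S)-2-[diphenyl(trimethylsilyloxy)methyl]-1-[(1E)-6-methylhept-1-en-1-yl]pyrrolidine (enamine) | CC(C)CCC/C=C/N1CCC[C@H]1C(c1ccccc1)(c1ccccc1)O[Si](C)(C)C | intermediate (not isolated)
21 | ring B o-quinone methide: 5-(benzyloxy)-8-isobutyryl-2,2-dimethyl-6-[(ring A aryl)methylidene]-3,4-dihydro-2H-chromen-7(6H)-one, ring A aryl = 5,7-bis(benzyloxy)-2,2-dimethyl-8-[(2R)-2-methylbutanoyl]chroman-6-yl | CC[C@@H](C)C(=O)c1c(OCc2ccccc2)c(C=C2C(=O)C(C(=O)C(C)C)=C3OC(C)(C)CCC3=C2OCc2ccccc2)c(OCc2ccccc2)c2c1OC(C)(C)CC2 | intermediate (not isolated)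
22 | lactol fused to ring B through O7: lactol carbon bears OH, C1' (R) bears the 4-methylpentyl chain, methine bears ring A; 3,4-trans; ring A, ring B and C1' clockwise with the methine H to the rear; anomeric mixture | CC[C@@H](C)C(=O)c1c(OCc2ccccc2)c([C@H]([C@@H](CCCC(C)C)C(O)O3)c2c(OCc4ccccc4)c4c(c(C(=O)C(C)C)c23)OC(C)(C)CC4)c(OCc2ccccc2)c2c1OC(C)(C)CC2 | intermediate
23 | ring-opened tautomer of 22: C1' formyl aldehyde with free 7-OH on ring B | CC[C@@H](C)C(=O)c1c(OCc2ccccc2)c([C@H]([C@@H](CCCC(C)C)C=O)c2c(OCc3ccccc3)c3c(c(C(=O)C(C)C)c2O)OC(C)(C)CC3)c(OCc2ccccc2)c2c1OC(C)(C)CC2 | intermediate (not isolated)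
24 | tribenzyl ether of the target (ring A 5,7-di-O-benzyl, ring B 5-O-benzyl; methine R) | CC[C@@H](C)C(=O)c1c(OCc2ccccc2)c([C@H](CCCCC(C)C)c2c(OCc3ccccc3)c3c(c(C(=O)C(C)C)c2O)OC(C)(C)CC3)c(OCc2ccccc2)c2c1OC(C)(C)CC2 | intermediate
25 | 1-[6-[(1R)-1-[5,7-dihydroxy-2,2-dimethyl-8-[(2R)-2-methylbutanoyl]chroman-6-yl]-6-methylheptyl]-5,7-dihydroxy-2,2-dimethylchroman-8-yl]-2-methylpropan-1-one | CC[C@@H](C)C(=O)c1c(O)c([C@H](CCCCC(C)C)c2c(O)c3c(c(C(=O)C(C)C)c2O)OC(C)(C)CC3)c(O)c2c1OC(C)(C)CC2 | target

**Step count**

Total: 13 steps. Longest linear sequence: 10 steps (steps 4 to 13, from acid 8 to 25); the ring B branch (steps 1 to 3) joins at step 10.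

**Steps most likely to fail**

1. Step 11. The enamine may add too slowly to the exocyclic carbon, which is flanked by the twisted ring A and the 5-benzyloxy group, so that the methide returns to the carbinol or re-adds sulfinate. The relative topicity may also be poor or opposite to the model, which would lower or invert the methine. Fallback, changing the nucleophile and the mode of activation: it sets out from sulfone 18 and comes back at 25.
   - Under aqueous NaHCO3 in CH2Cl2 with a bifunctional cinchona squaramide, Meldrum's acid adds to methide 21. The catalyst is 3-[[3,5-bis(trifluoromethyl)phenyl]amino]-4-[[(8α,9S)-6'-methoxycinchonan-9-yl]amino]cyclobut-3-ene-1,2-dione or its quinidine-derived pseudoenantiomer, whichever delivers the target methine. Meldrum's acid is small and has no temporary stereocentre.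
   - The adduct closes on O7 with loss of acetone and CO2 (warming with p-TsOH in toluene if needed) to give the 3-unsubstituted dihydrocoumarin F1. This is the known hydrogen-bond catalysed addition of Meldrum's acid to o-quinone methides from 2-(1-sulfonylalkyl)phenols, and here the catalyst sets the methine directly.
   - i-Bu2AlH (1.05 equiv, CH2Cl2, −78 °C) should reduce the aryl ester in preference to the hindered ketones to give lactol F2.
   - Wittig olefination of F2 with the ylide from (3-methylbutyl)triphenylphosphonium bromide and KN(SiMe3)2 (3 equiv, THF, −78 °C to rt) gives Z-alkene F3, in which the former lactone carbon is the second chain carbon.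
   - H2 over 10% Pd/C saturates the alkene and removes the three benzyl groups to give 25.

2. Step 12. The lactol may open too little, or the hindered α-branched formyl group may insert slowly. β-Hydride elimination from the alkyl rhodium hydride may give alkenes, and towards the methine this would erase the stereocentre. Heating may also trigger retro-addition through the methide. Fallback, replacing decarbonylation by a room-temperature radical decarboxylation: it sets out from lactol 22 and comes back at 25.
   - Cs2CO3 and BnBr in DMF at rt trap the ring-opened phenoxide as the ring B 7-O-benzyl aldehyde F4; epimerisation at C1' is of no consequence.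
   - Pinnick oxidation (NaClO2, NaH2PO4, 2-methylbut-2-ene, t-BuOH/H2O) gives acid F5.
   - Barton decarboxylation: (COCl)2, then the sodium salt of 2-mercaptopyridine N-oxide, gives thiohydroxamate ester F6. Photolysis with t-BuSH in THF at rt then gives tetrabenzyl ether F7; the C1' radical is quenched by hydrogen-atom transfer, so no metal alkyl is involved.
   - H2 over 10% Pd/C removes the four benzyl groups to give 25.

3. Step 10. Hydroxyalkylation by the hindered, electron-rich aldehyde may be slow under acid. The benzhydryl cation may lose an ortho benzyl group, and the sulfone may ionise during isolation. Fallback, separating C–C bond formation from sulfination and making the C–C bond without acid: it sets out from 7 and 16 and comes back at 18.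
   - The bromomagnesium phenoxide of 7 (EtMgBr, 1.0 equiv, CH2Cl2/toluene, 0 °C) adds to aldehyde 16 by chelate-directed, ortho-specific hydroxyalkylation to give carbinol 17, which is isolated here.
   - Brief treatment of 17 with p-TolSO2H in CH2Cl2 at rt then gives 18. No new compound is involved.

**Further compounds**

F1 | step 11 | dihydrocoumarin fused to ring B through O7, C3 unsubstituted, methine as in the target | CC[C@@H](C)C(=O)c1c(OCc2ccccc2)c([C@H](CC(=O)O3)c2c(OCc4ccccc4)c4c(c(C(=O)C(C)C)c23)OC(C)(C)CC4)c(OCc2ccccc2)c2c1OC(C)(C)CC2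
F2 | step 11 | lactol from F1, anomeric mixture | CC[C@@H](C)C(=O)c1c(OCc2ccccc2)c([C@H](CC(O)O3)c2c(OCc4ccccc4)c4c(c(C(=O)C(C)C)c23)OC(C)(C)CC4)c(OCc2ccccc2)c2c1OC(C)(C)CC2
F3 | step 11 | Z-alkene: tribenzyl ether with a (2Z)-5-methylhex-2-en-1-yl chain on the methine and free 7-OH on ring B | CC[C@@H](C)C(=O)c1c(OCc2ccccc2)c([C@H](C/C=C\CC(C)C)c2c(OCc3ccccc3)c3c(c(C(=O)C(C)C)c2O)OC(C)(C)CC3)c(OCc2ccccc2)c2c1OC(C)(C)CC2
F4 | step 12 | open-chain C1' aldehyde with ring B 7-O-benzyl (tetrabenzyl), C1' epimers | CC[C@@H](C)C(=O)c1c(OCc2ccccc2)c([C@H](C(CCCC(C)C)C=O)c2c(OCc3ccccc3)c3c(c(C(=O)C(C)C)c2OCc2ccccc2)OC(C)(C)CC3)c(OCc2ccccc2)c2c1OC(C)(C)CC2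
F5 | step 12 | carboxylic acid from F4 | CC[C@@H](C)C(=O)c1c(OCc2ccccc2)c([C@H](C(CCCC(C)C)C(=O)O)c2c(OCc3ccccc3)c3c(c(C(=O)C(C)C)c2OCc2ccccc2)OC(C)(C)CC3)c(OCc2ccccc2)c2c1OC(C)(C)CC2
F6 | step 12 | Barton ester of F5 (O-acyl N-hydroxypyridine-2-thione) | CC[C@@H](C)C(=O)c1c(OCc2ccccc2)c([C@H](C(CCCC(C)C)C(=O)ON2C=CC=CC2=S)c2c(OCc3ccccc3)c3c(c(C(=O)C(C)C)c2OCc2ccccc2)OC(C)(C)CC3)c(OCc2ccccc2)c2c1OC(C)(C)CC2
F7 | step 12 | tetrabenzyl ether of the target (methine as in the target) | CC[C@@H](C)C(=O)c1c(OCc2ccccc2)c([C@H](CCCCC(C)C)c2c(OCc3ccccc3)c3c(c(C(=O)C(C)C)c2OCc2ccccc2)OC(C)(C)CC3)c(OCc2ccccc2)c2c1OC(C)(C)CC2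
F0 | step 10 | none | none
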